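**Retrosynthetic overview**
1. Target ⇐ bis-acetylation of the 2,6-diol ⇐ chelation-controlled reduction of a C6 ketone.
2. Ten-membered carbocycle (last ring) ⇐ ring expansion of a six-membered α,β-epoxy δ-lactone: C7 (γ-carbon of a 3-(bromomethyl)butenolide) acylates at C6 and the lactone C6–O(C2) bond breaks, which also unveils the α-methylene lactone and the C2 hydroxyl.
3. Bromomethylbutenolide (third ring) ⇐ esterification of the C8 carbinol with 2-(bromomethyl)acrylic acid, then ring-closing metathesis.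
4. Epoxide (second ring) ⇐ trans-selective nucleophilic epoxidation of a dihydropyranone (first ring) ⇐ catalytic asymmetric vinylogous aldol–lactonisation (C2–C3 bond, sets C2).
5. Hydroxy enal ⇐ catalytic asymmetric vinylogous Mukaiyama aldol of crotonaldehyde with a senecioate dienolate (C8–C9 bond, sets C8 and the E-alkene).

Assumption: germacrane numbering is used (ring C1–C10, lactone carbons C11–C13; target is 1(10)E,2S,4R,5S,6S,7R,8S), and in steps 2 and 5 the catalyst enantiomer is taken to be the one that gives the drawn configuration.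

**Step 1**
Reactants: 1 methyl 3-methylbut-2-enoate
Product: 2 tert-butyl[(1-methoxy-3-methylbuta-1,3-dien-1-yl)oxy]dimethylsilane
Conditions: LiN(iPr)2, THF, −78 °C; TBSCl, DMPU, −78 °C to rt
Reagents that add atoms: tert-butyldimethylsilyl chloride, CC(C)(C)[Si](C)(C)Cl
Why: γ-Deprotonation of the senecioate and O-silylation (silyl ketene acetal formation) give the silyl dienolate needed for the vinylogous Mukaiyama aldol.

**Step 2**
Reactants: 2 tert-butyl[(1-methoxy-3-methylbuta-1,3-dien-1-yl)oxy]dimethylsilane; 3 (E)-but-2-enal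
Product: 4 methyl (2E,5S,6E)-5-hydroxy-3-methylocta-2,6-dienoate
Conditions: SiCl4 (1.1 equiv), chiral binaphthyldiamine-derived bisphosphoramide (5 mol%), iPr2NEt (10 mol%), CH2Cl2, −78 °C; aq NaHCO3
Reagents that add atoms: none
Why: Lewis-base-catalysed, SiCl4-mediated vinylogous Mukaiyama aldol, in which the γ-carbon of 2 adds 1,2 to the aldehyde held by the chiral phosphoramide-bound silyl cation, setting 5S by catalyst control and giving the 2E enoate.

**Step 3**
Reactants: 4 methyl (2E,5S,6E)-5-hydroxy-3-methylocta-2,6-dienoate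
Product: 5 (2E,5S,6E)-3-methylocta-2,6-diene-1,5-diol
Conditions: iBu2AlH (3.2 equiv), CH2Cl2, −78 to 0 °C
Reagents that add atoms: none
Why: 1,2-Hydride reduction of the conjugated ester to the allylic alcohol leaves both alkenes and the carbinol centre untouched.

**Step 4**
Reactants: 5 (2E,5S,6E)-3-methylocta-2,6-diene-1,5-diol
Product: 6 (2E,5S,6E)-5-hydroxy-3-methylocta-2,6-dienal
Conditions: TEMPO (10 mol%), PhI(OAc)2 (1.1 equiv), CH2Cl2, 0 °C to rt
Reagents that add atoms: none
Why: Oxoammonium (TEMPO) oxidation is selective for the primary allylic alcohol over the secondary one and does not isomerise the E-enal.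

**Step 5**
Reactants: 6 (2E,5S,6E)-5-hydroxy-3-methylocta-2,6-dienal; 7 methyl 3-methylbut-3-enoate
Product: 8 (6S)-6-[(1E,4S,5E)-4-hydroxy-2-methylhepta-1,5-dien-1-yl]-4-methyl-5,6-dihydro-2H-pyran-2-one
Conditions: Cu(MeCN)4PF6 (5 mol%), (S)-DTBM-SEGPHOS (6 mol%), Et3N (10 mol%), THF, 0 °C
Reagents that add atoms: none
Why: Direct catalytic asymmetric vinylogous aldol–lactonisation, in which the soft monovalent copper dienolate of 7 adds through its γ-carbon to the aldehyde in the chiral bisphosphine pocket (sets 6S by catalyst control, the remote carbinol has no influence) and the Z-aldolate closes to the dihydropyranone with loss of methanol.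

**Step 6**
Reactants: 8 (6S)-6-[(1E,4S,5E)-4-hydroxy-2-methylhepta-1,5-dien-1-yl]-4-methyl-5,6-dihydro-2H-pyran-2-one
Product: 9 (1R,4S,6R)-4-[(1E,4S,5E)-4-hydroxy-2-methylhepta-1,5-dien-1-yl]-6-methyl-3,7-dioxabicyclo[4.1.0]heptan-2-one
Conditions: t-BuOOH (3 equiv), nBuLi (2 equiv), THF, −78 to 0 °C
Reagents that add atoms: tert-butyl hydroperoxide, CC(C)(C)OO
Why: Weitz–Scheffer nucleophilic epoxidation, in which the weakly basic peroxide anion adds to the β-carbon axially and anti to the ring substituent and the enolate closes on oxygen, so the cis-fused epoxide forms trans to the side chain (sets both epoxide centres) while the electron-rich alkenes are inert.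

**Step 7**
Reactants: 9 (1R,4S,6R)-4-[(1E,4S,5E)-4-hydroxy-2-methylhepta-1,5-dien-1-yl]-6-methyl-3,7-dioxabicyclo[4.1.0]heptan-2-one; 10 2-(bromomethyl)prop-2-enoic acid
Product: 11 (2E,4S,5E... written out) (1E,4S,5E)-2-methyl-1-[(1R,4S,6R)-6-methyl-2-oxo-3,7-dioxabicyclo[4.1.0]heptan-4-yl]hepta-1,5-dien-4-yl 2-(bromomethyl)prop-2-enoate
Conditions: DCC, DMAP (5 mol%), CH2Cl2, 0 °C
Reagents that add atoms: none
Why: Steglich esterification acylates the only free hydroxyl with retention at the carbinol carbon; low DMAP loading and 0 °C spare the allylic bromide.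

**Step 8**
Reactants: 11 (1E,4S,5E)-2-methyl-1-[(1R,4S,6R)-6-methyl-2-oxo-3,7-dioxabicyclo[4.1.0]heptan-4-yl]hepta-1,5-dien-4-yl 2-(bromomethyl)prop-2-enoate
Product: 12 (5S)-3-(bromomethyl)-5-{(2E)-2-methyl-3-[(1R,4S,6R)-6-methyl-2-oxo-3,7-dioxabicyclo[4.1.0]heptan-4-yl]prop-2-en-1-yl}furan-2(5H)-one
Conditions: second-generation Hoveyda–Grubbs catalyst (5 mol%), toluene, 80 °C
Reagents that add atoms: none
Why: Ring-closing metathesis between the propenyl group and the acrylate gives the five-membered butenolide with loss of propene; the trisubstituted alkene cannot compete because it would give a four-membered or tetrasubstituted ring alkene.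

**Step 9**
Reactants: 12 (5S)-3-(bromomethyl)-5-{(2E)-2-methyl-3-[(1R,4S,6R)-6-methyl-2-oxo-3,7-dioxabicyclo[4.1.0]heptan-4-yl]prop-2-en-1-yl}furan-2(5H)-one
Product: 15 (1(10)E)-4,5-epoxy-2,6-dihydroxygermacra-1(10),11(13)-dien-12,8-olide, via allylic zinc bromide 13 (not isolated), via ten-membered hydroxy ketone 14 (not isolated)
Conditions: Zn dust, LiCl, THF, 25 °C, slow addition to 2 mM; then Zn(BH4)2, Et2O, −78 to −30 °C; aq NH4Cl
Reagents that add atoms: none
Why: Proposed new method: a zinc-mediated intramolecular Barbier-type nucleophilic acyl substitution that expands the six-membered lactone to the ten-membered carbocycle – zinc inserts into the allylic C–Br bond, allylic zinc bromide 13 attacks through its γ-carbon (C7, SE2′, anti to the C8 side chain, giving the trans lactone fusion) the lactone carbonyl activated by the α-epoxide and by zinc chelation, and the bridged zinc hemiketalate, strained by the E-alkene, collapses by cleavage of the ring C–O bond to keto alkoxide 14 (the nucleophile is spent and the solution dilute, so no second addition), which Zn(BH4)2 then reduces under epoxide-oxygen chelation control to the erythro 6S alcohol; the closest known reactions are the SmI2-mediated intramolecular Barbier acyl substitution of halo lactones to ring-expanded hydroxy ketones and the macrocyclic Barbier allylation of epoxy aldehydes by 2-(bromomethyl)acrylates, and the chelation-controlled Zn(BH4)2 reduction of α,β-epoxy ketones is itself known.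

**Step 10**
Reactants: 15 (1(10)E)-4,5-epoxy-2,6-dihydroxygermacra-1(10),11(13)-dien-12,8-olide
Product: 16 (1(10)E,2S,4R,5S,6S,7R,8S)-2,6-diacetoxy-4,5-epoxygermacra-1(10),11(13)-dien-12,8-olide
Conditions: Ac2O, pyridine, DMAP (5 mol%), CH2Cl2, 0 °C
Reagents that add atoms: acetic anhydride, CC(=O)OC(C)=O
Why: Mild acylation esterifies both secondary hydroxyls with retention and does not open the epoxide or add to the α-methylene lactone.

**Compound list**
1 | methyl 3-methylbut-2-enoate | CC(C)=CC(=O)OC | starting material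
2 | tert-butyl[(1-methoxy-3-methylbuta-1,3-dien-1-yl)oxy]dimethylsilane (ketene acetal geometry not relevant, used as formed) | C=C(C)C=C(OC)O[Si](C)(C)C(C)(C)C | intermediate
3 | (E)-but-2-enal (crotonaldehyde) | C/C=C/C=O | starting material
4 | methyl (2E,5S,6E)-5-hydroxy-3-methylocta-2,6-dienoate | C/C=C/[C@@H](O)C/C(C)=C/C(=O)OC | intermediate
5 | (2E,5S,6E)-3-methylocta-2,6-diene-1,5-diol | C/C=C/[C@@H](O)C/C(C)=C/CO | intermediate
6 | (2E,5S,6E)-5-hydroxy-3-methylocta-2,6-dienal | C/C=C/[C@@H](O)C/C(C)=C/C=O | intermediate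
7 | methyl 3-methylbut-3-enoate | C=C(C)CC(=O)OC | starting material
8 | (6S)-6-[(1E,4S,5E)-4-hydroxy-2-methylhepta-1,5-dien-1-yl]-4-methyl-5,6-dihydro-2H-pyran-2-one | C/C=C/[C@@H](O)C/C(C)=C/[C@@H]1CC(C)=CC(=O)O1 | intermediate
9 | (1R,4S,6R)-4-[(1E,4S,5E)-4-hydroxy-2-methylhepta-1,5-dien-1-yl]-6-methyl-3,7-dioxabicyclo[4.1.0]heptan-2-one | C/C=C/[C@@H](O)C/C(C)=C/[C@@H]1C[C@@]2(C)O[C@H]2C(=O)O1 | intermediate
10 | 2-(bromomethyl)prop-2-enoic acid | C=C(CBr)C(=O)O | starting material
11 | (1E,4S,5E)-2-methyl-1-[(1R,4S,6R)-6-methyl-2-oxo-3,7-dioxabicyclo[4.1.0]heptan-4-yl]hepta-1,5-dien-4-yl 2-(bromomethyl)prop-2-enoate | C/C=C/[C@@H](OC(=O)C(=C)CBr)C/C(C)=C/[C@@H]1C[C@@]2(C)O[C@H]2C(=O)O1 | intermediate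
12 | (5S)-3-(bromomethyl)-5-{(2E)-2-methyl-3-[(1R,4S,6R)-6-methyl-2-oxo-3,7-dioxabicyclo[4.1.0]heptan-4-yl]prop-2-en-1-yl}furan-2(5H)-one | BrCC1=C[C@H](C/C(C)=C/[C@@H]2C[C@@]3(C)O[C@H]3C(=O)O2)OC1=O | intermediate
13 | allylic zinc bromide of 12 (ZnBr in place of Br on the butenolide CH2) | Br[Zn]CC1=C[C@H](C/C(C)=C/[C@@H]2C[C@@]3(C)O[C@H]3C(=O)O2)OC1=O | intermediate
14 | (1(10)E)-4,5-epoxy-2-hydroxy-6-oxogermacra-1(10),11(13)-dien-12,8-olide, C2, C4, C5, C7 and C8 arranged as in 16 | C=C1C(=O)O[C@H]2C/C(C)=C/[C@@H](O)C[C@@]3(C)O[C@H]3C(=O)[C@H]12 | intermediate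
15 | (1(10)E)-4,5-epoxy-2,6-dihydroxygermacra-1(10),11(13)-dien-12,8-olide, all six stereocentres arranged as in 16 | C=C1C(=O)O[C@H]2C/C(C)=C/[C@@H](O)C[C@@]3(C)O[C@H]3[C@@H](O)[C@H]12 | intermediate
16 | (1(10)E,2S,4R,5S,6S,7R,8S)-2,6-diacetoxy-4,5-epoxygermacra-1(10),11(13)-dien-12,8-olide | C=C1C(=O)O[C@H]2C/C(C)=C/[C@@H](OC(C)=O)C[C@@]3(C)O[C@H]3[C@@H](OC(C)=O)[C@H]12 | target

**Totals**
Total steps: 10. Longest linear sequence: 10.

**Steps most likely to fail**

Step 9 (the new ring expansion). An ester-substituted allylic zinc may be too weak a nucleophile for a lactone, the allylic bromide may dimerise, keto alkoxide 14 is a β-acyloxy ketone that can epimerise at C7 or eliminate, and the facial selectivity of the reduction at C6 is untested in this ring. The fallback sets out from 12 and uses known chemistry: iBu2AlH (1.05 equiv, CH2Cl2, −78 °C) reduces the epoxy δ-lactone, which is more electrophilic than the conjugated butenolide, to the lactol (5S)-3-(bromomethyl)-5-{(2E)-3-[(1R,4S,6R)-2-hydroxy-6-methyl-3,7-dioxabicyclo[4.1.0]heptan-4-yl]-2-methylprop-2-en-1-yl}furan-2(5H)-one F1. Its hydroxy-aldehyde tautomer is then closed by the established CrCl2-mediated macrocyclic Barbier allylation (THF/DMF, 25 °C, high dilution), with Felkin-type addition to the epoxy aldehyde and attack anti to the C8 side chain. This is an open-chain macrocyclisation with no ketone stage, and it comes back to the route at 15.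

Step 8 (ring-closing metathesis). The electron-poor 1,1-disubstituted acrylate closes slowly and the allylic bromide may interfere with the ruthenium carbene. The fallback sets out from 9 and installs the bromide after ring closure. Steglich esterification with 2-{[tert-butyl(dimethyl)silyl]oxymethyl}prop-2-enoic acid gives (1E,4S,5E)-2-methyl-1-[(1R,4S,6R)-6-methyl-2-oxo-3,7-dioxabicyclo[4.1.0]heptan-4-yl]hepta-1,5-dien-4-yl 2-{[tert-butyl(dimethyl)silyl]oxymethyl}prop-2-enoate F2. Metathesis with the second-generation Hoveyda–Grubbs catalyst gives the silyloxymethyl butenolide (5S)-3-{[tert-butyl(dimethyl)silyl]oxymethyl}-5-{(2E)-2-methyl-3-[(1R,4S,6R)-6-methyl-2-oxo-3,7-dioxabicyclo[4.1.0]heptan-4-yl]prop-2-en-1-yl}furan-2(5H)-one F3. Bu4NF buffered with AcOH frees the hydroxymethyl butenolide (5S)-3-(hydroxymethyl)-5-{(2E)-2-methyl-3-[(1R,4S,6R)-6-methyl-2-oxo-3,7-dioxabicyclo[4.1.0]heptan-4-yl]prop-2-en-1-yl}furan-2(5H)-one F4, and CBr4/PPh3 converts it to the bromide, coming back at 12.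

Step 5 (asymmetric vinylogous aldol–lactonisation). The hindered β,β-disubstituted enal with a free hydroxyl may react slowly or with low selectivity. The fallback sets out from 6 and gives up catalyst control: the dianion of 3-methylbut-2-enoic acid (LiN(iPr)2, THF, 0 °C, excess to allow for the free hydroxyl) adds through its γ-carbon and acidification lactonises the adduct. This gives 8 together with its epimer (6R)-6-[(1E,4S,5E)-4-hydroxy-2-methylhepta-1,5-dien-1-yl]-4-methyl-5,6-dihydro-2H-pyran-2-one F5; the two are diastereomers and are separated by chromatography, and the route is rejoined at 8.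

**Further compounds**
F1 | step 9 | (5S)-3-(bromomethyl)-5-{(2E)-3-[(1R,4S,6R)-2-hydroxy-6-methyl-3,7-dioxabicyclo[4.1.0]heptan-4-yl]-2-methylprop-2-en-1-yl}furan-2(5H)-one (lactol, anomeric mixture) | BrCC1=C[C@H](C/C(C)=C/[C@@H]2C[C@@]3(C)O[C@H]3C(O)O2)OC1=O
F2 | step 8 | (1E,4S,5E)-2-methyl-1-[(1R,4S,6R)-6-methyl-2-oxo-3,7-dioxabicyclo[4.1.0]heptan-4-yl]hepta-1,5-dien-4-yl 2-{[tert-butyl(dimethyl)silyl]oxymethyl}prop-2-enoate | C/C=C/[C@@H](OC(=O)C(=C)CO[Si](C)(C)C(C)(C)C)C/C(C)=C/[C@@H]1C[C@@]2(C)O[C@H]2C(=O)O1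
F3 | step 8 | (5S)-3-{[tert-butyl(dimethyl)silyl]oxymethyl}-5-{(2E)-2-methyl-3-[(1R,4S,6R)-6-methyl-2-oxo-3,7-dioxabicyclo[4.1.0]heptan-4-yl]prop-2-en-1-yl}furan-2(5H)-one | CC(C)(C)[Si](C)(C)OCC1=C[C@H](C/C(C)=C/[C@@H]2C[C@@]3(C)O[C@H]3C(=O)O2)OC1=O
F4 | step 8 | (5S)-3-(hydroxymethyl)-5-{(2E)-2-methyl-3-[(1R,4S,6R)-6-methyl-2-oxo-3,7-dioxabicyclo[4.1.0]heptan-4-yl]prop-2-en-1-yl}furan-2(5H)-one | OCC1=C[C@H](C/C(C)=C/[C@@H]2C[C@@]3(C)O[C@H]3C(=O)O2)OC1=O
F5 | step 5 | (6R)-6-[(1E,4S,5E)-4-hydroxy-2-methylhepta-1,5-dien-1-yl]-4-methyl-5,6-dihydro-2H-pyran-2-one | C/C=C/[C@@H](O)C/C(C)=C/[C@H]1CC(C)=CC(=O)O1
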